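**Retrosynthetic overview**
- Number the side chain from benzylic C1' to C15'. The unit C7'H2–C8'=C9'(Z)–C10'H(OAc) is a but-2-ene-1,4-diyl fragment substituted at both ends. This is the pattern left by a 1,4-addition across a diene C7'=C8'–C9'=C10'.
- Late stage: the two phenol silyl ethers are removed last, after the C10' acetate is installed. The C6'–C7' bond is disconnected to a primary allylic acetate and a 6-arylhexyl Grignard reagent under copper catalysis.
- The allyl partner comes from (R,Z)-non-2-ene-1,4-diol. The diol comes from the enantioselective Pt-catalysed 1,4-diboration of (E)-nona-1,3-diene, which is made by Wittig methylenation of (E)-oct-2-enal.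
- The arylhexyl bromide comes from bis-TIPS 5-bromoresorcinol and 6-bromohex-1-ene by hydroboration and B-alkyl Suzuki–Miyaura coupling.
- No ring is formed. The only ring, the resorcinol benzene ring, is bought.

Key step: step 2

Assumption: the (R,R)-TADDOL-derived ligand is written for the (R)-series. The sense of induction is checked at diol 5 (MTPA esters) before scale-up, and if it is opposite the equally available (S,S)-ligand is used with nothing else changed.

**Step 1**
Reactants: 1 (E)-oct-2-enal
Product: 2 (E)-nona-1,3-diene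
Conditions: Ph3PCH3Br, KOtBu, THF, 0 °C → rt; pentane extraction, distillation
Reagents that add atoms: methyltriphenylphosphonium bromide, C[P+](c1ccccc1)(c1ccccc1)c1ccccc1.[Br-]
Why: Wittig methylenation, in which the non-stabilised ylide adds only to the aldehyde carbonyl, so the existing E alkene passes unchanged into the terminal diene.

**Step 2**
Reactants: 2 (E)-nona-1,3-diene; 3 bis(pinacolato)diboron
Product: 4 (2Z,4R)-1,4-bis(4,4,5,5-tetramethyl-1,3,2-dioxaborolan-2-yl)non-2-ene
Conditions: Pt(dba)3 (3 mol %), (R,R)-TADDOL-derived phenylphosphonite with 3,5-dialkylphenyl groups (6 mol %), THF, 60 °C; concentrated and passed through a short silica plug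
Reagents that add atoms: none
Why: Phosphonite-ligated Pt(0) inserts into the B–B bond of 3, the resulting bis(boryl)platinum(II) complex binds 2 in its s-cis form, and migratory insertion of the unsubstituted C7'=C8' terminus into one Pt–B bond makes C7'–B and an anti-configured π-allyl platinum boryl over C8'–C10'. Reductive elimination at the pentyl-bearing terminus makes C10'–B and leaves the alkene at C8'=C9', Z because the anti π-allyl inherits the s-cis shape of the bound diene. The closest known reaction type is the platinum-catalysed enantioselective 1,4-diboration of (E)-1-alkylbuta-1,3-dienes, the class to which 2 belongs. No ring is closed. The single new stereocentre C10' is controlled by the C2-symmetric TADDOL backbone, whose aryl groups decide which diene face lies on platinum, and boron is delivered to that same face. The step needs 1,4- over 1,2-addition, Z geometry and one enantioface: the E-monosubstituted diene reaches the s-cis conformer without allylic strain and so secures the first two, and the ligand antipode secures the third.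

**Step 3**
Reactants: 4 (2Z,4R)-1,4-bis(pinacolboryl)non-2-ene
Product: 5 (2Z,4R)-non-2-ene-1,4-diol
Conditions: 30 % H2O2, 3 M NaOH, THF, 0 °C → rt
Reagents that add atoms: hydrogen peroxide, OO
Why: Alkaline peroxide oxidation of organoboronates, in which hydroperoxide adds to each boron and carbon migrates from B to O with retention, so C10' becomes the (R)-carbinol and the Z alkene stays in place.

**Step 4**
Reactants: 5 (2Z,4R)-non-2-ene-1,4-diol
Product: 6 (2Z,4R)-4-hydroxynon-2-en-1-yl acetate
Conditions: AcCl (1.05 equiv), 2,4,6-collidine, CH2Cl2, −78 °C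
Reagents that add atoms: acetyl chloride, CC(=O)Cl
Why: Sterically controlled selective O-acylation, in which acetyl chloride with the hindered base at low temperature should acylate the primary C7' hydroxyl well before the secondary C10' hydroxyl, and the acetate is too poor a leaving group without a metal to let the cis-disposed free hydroxyl close a 2,5-dihydrofuran.

**Step 5**
Reactants: 6 (2Z,4R)-4-hydroxynon-2-en-1-yl acetate
Product: 7 (2Z,4R)-4-(triethylsilyloxy)non-2-en-1-yl acetate
Conditions: TESCl, imidazole, CH2Cl2, 0 °C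
Reagents that add atoms: chlorotriethylsilane, CC[Si](Cl)(CC)CC
Why: Imidazole-promoted silylation at oxygen leaves the C10'–O bond and its configuration untouched, and TES is chosen because mild acid later removes it beside aryl TIPS ethers.

**Step 6**
Reactants: 8 5-bromoresorcinol
Product: 9 1-bromo-3,5-bis(triisopropylsilyloxy)benzene
Conditions: TIPSCl (2.3 equiv), imidazole, DMF, rt
Reagents that add atoms: chlorotriisopropylsilane, CC(C)[Si](Cl)(C(C)C)C(C)C
Why: Imidazole-promoted silylation of both phenols gives aryl TIPS ethers that should withstand aqueous phosphate base and Grignard reagents and fall to fluoride at the end.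

**Step 7**
Reactants: 10 6-bromohex-1-ene; 9 1-bromo-3,5-bis(triisopropylsilyloxy)benzene
Product: 12 1-(6-bromohexyl)-3,5-bis(triisopropylsilyloxy)benzene, via B-(6-bromohexyl)-9-BBN 11 (not isolated)
Conditions: 9-BBN, THF, 0 °C → rt; then 9, PdCl2(dppf) (3 mol %), aq K3PO4, THF–DMF, 50 °C
Reagents that add atoms: 9-borabicyclo[3.3.1]nonane, B1C2CCCC1CCC2 (its boron framework is held by 11 only)
Why: Anti-Markovnikov hydroboration followed by B-alkyl Suzuki–Miyaura coupling, in which dppf-ligated palladium inserts into the aryl C–Br bond and not into the unactivated primary alkyl C–Br bond, so the bromide needed for the Grignard reagent is carried through.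

**Step 8**
Reactants: 12 1-(6-bromohexyl)-3,5-bis(triisopropylsilyloxy)benzene; 7 (2Z,4R)-4-(triethylsilyloxy)non-2-en-1-yl acetate
Product: 14 triethyl{(6R,7Z)-15-[3,5-bis(triisopropylsilyloxy)phenyl]pentadec-7-en-6-yloxy}silane, via arylhexylmagnesium bromide 13 (not isolated)
Conditions: 12, Mg (I2-activated), THF, 40 °C; then Li2CuCl4 (5 mol %), THF, −30 °C, 7 added to the Grignard/copper mixture (13 in 1.4-fold amount), → 0 °C; aq NH4Cl
Reagents that add atoms: magnesium, [Mg] (held by 13 only)
Why: Copper-catalysed Grignard allylic substitution with Li2CuCl4 in THF keeps the Grignard reagent in excess over copper so that a dialkylcuprate is the carrier, which favours direct α-attack at unhindered primary C7' over γ-attack at C9' shielded by the silyloxy-bearing C10', should retain the Z alkene at low temperature, and does not touch the C10'–O bond.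

**Step 9**
Reactants: 14 TES ether of the coupled product
Product: 15 (6R,7Z)-15-[3,5-bis(triisopropylsilyloxy)phenyl]pentadec-7-en-6-ol
Conditions: PPTS (cat.), MeOH–CH2Cl2, 0 °C → rt
Reagents that add atoms: none
Why: Acid-catalysed methanolysis of a silyl ether, in which the small alkyl TES group is cleaved at silicon far faster than the bulky, acid-resistant aryl TIPS ethers, and the acid is too weak to ionise the allylic C10'–O bond.

**Step 10**
Reactants: 15 (6R,7Z)-15-[3,5-bis(triisopropylsilyloxy)phenyl]pentadec-7-en-6-ol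
Product: 16 (6R,7Z)-15-[3,5-bis(triisopropylsilyloxy)phenyl]pentadec-7-en-6-yl acetate
Conditions: Ac2O, pyridine, DMAP (cat.), CH2Cl2, 0 °C → rt
Reagents that add atoms: acetic anhydride, CC(=O)OC(C)=O
Why: DMAP-catalysed acetylation takes place at oxygen, so the (R) configuration at C10' is retained and no other free hydroxyl competes.

**Step 11**
Reactants: 16 (6R,7Z)-15-[3,5-bis(triisopropylsilyloxy)phenyl]pentadec-7-en-6-yl acetate
Product: 17 (6R,7Z)-15-(3,5-dihydroxyphenyl)pentadec-7-en-6-yl acetate (target)
Conditions: TBAF (2.2 equiv), AcOH (2.5 equiv), THF, 0 °C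
Reagents that add atoms: none
Why: Fluoride-mediated desilylation, in which aryl silyl ethers are highly fluoride-labile and the acetic acid buffer protonates each phenoxide as it forms, so the allylic acetate should suffer neither cleavage nor acyl transfer.

**Compound list**
1 | (E)-oct-2-enal | CCCCC/C=C/C=O | starting material
2 | (E)-nona-1,3-diene | CCCCC/C=C/C=C | intermediate
3 | bis(pinacolato)diboron | CC1(C)OB(OC1(C)C)B1OC(C)(C)C(C)(C)O1 | starting material
4 | (2Z,4R)-1,4-bis(4,4,5,5-tetramethyl-1,3,2-dioxaborolan-2-yl)non-2-ene | CCCCC[C@H](/C=C\CB1OC(C)(C)C(C)(C)O1)B1OC(C)(C)C(C)(C)O1 | intermediate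
5 | (2Z,4R)-non-2-ene-1,4-diol | CCCCC[C@H](/C=C\CO)O | intermediate
6 | (2Z,4R)-4-hydroxynon-2-en-1-yl acetate | CCCCC[C@H](/C=C\COC(C)=O)O | intermediate
7 | (2Z,4R)-4-(triethylsilyloxy)non-2-en-1-yl acetate | CCCCC[C@H](/C=C\COC(C)=O)O[Si](CC)(CC)CC | intermediate
8 | 5-bromoresorcinol | Oc1cc(O)cc(Br)c1 | starting material
9 | 1-bromo-3,5-bis(triisopropylsilyloxy)benzene | Brc1cc(O[Si](C(C)C)(C(C)C)C(C)C)cc(O[Si](C(C)C)(C(C)C)C(C)C)c1 | intermediate
10 | 6-bromohex-1-ene | C=CCCCCBr | starting material
11 | B-(6-bromohexyl)-9-borabicyclo[3.3.1]nonane | BrCCCCCCB1C2CCCC1CCC2 | intermediate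
12 | 1-(6-bromohexyl)-3,5-bis(triisopropylsilyloxy)benzene | BrCCCCCCc1cc(O[Si](C(C)C)(C(C)C)C(C)C)cc(O[Si](C(C)C)(C(C)C)C(C)C)c1 | intermediate
13 | 6-[3,5-bis(triisopropylsilyloxy)phenyl]hexylmagnesium bromide | Br[Mg]CCCCCCc1cc(O[Si](C(C)C)(C(C)C)C(C)C)cc(O[Si](C(C)C)(C(C)C)C(C)C)c1 | intermediate
14 | triethyl{(6R,7Z)-15-[3,5-bis(triisopropylsilyloxy)phenyl]pentadec-7-en-6-yloxy}silane | CCCCC[C@H](/C=C\CCCCCCCc1cc(O[Si](C(C)C)(C(C)C)C(C)C)cc(O[Si](C(C)C)(C(C)C)C(C)C)c1)O[Si](CC)(CC)CC | intermediate
15 | (6R,7Z)-15-[3,5-bis(triisopropylsilyloxy)phenyl]pentadec-7-en-6-ol | CCCCC[C@H](/C=C\CCCCCCCc1cc(O[Si](C(C)C)(C(C)C)C(C)C)cc(O[Si](C(C)C)(C(C)C)C(C)C)c1)O | intermediate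
16 | (6R,7Z)-15-[3,5-bis(triisopropylsilyloxy)phenyl]pentadec-7-en-6-yl acetate | CCCCC[C@H](/C=C\CCCCCCCc1cc(O[Si](C(C)C)(C(C)C)C(C)C)cc(O[Si](C(C)C)(C(C)C)C(C)C)c1)OC(C)=O | intermediate
17 | (6R,7Z)-15-(3,5-dihydroxyphenyl)pentadec-7-en-6-yl acetate | CCCCC[C@H](/C=C\CCCCCCCc1cc(O)cc(O)c1)OC(C)=O | target

**Total step count:** 11. **Longest linear sequence:** 9 steps (steps 1–5, then 8–11).

**Steps most likely to fail**

Step 8.
- What may go wrong: attack of the organocopper species at the γ-carbon C9' with allylic transposition, leakage of Z into E through σ–π–σ equilibration of the allylcopper intermediate, carbonyl attack on the acetate, or Wurtz-type dimerisation during magnesium insertion.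
- The fallback sets out from 7 and 12 and comes back at 14. It replaces the metal-allyl pathway by a plain SN2 alkylation of a sulfone-stabilised carbanion.
- Acetate 7 is methanolysed (K2CO3, MeOH, 0 °C) to (R,Z)-4-(triethylsilyloxy)non-2-en-1-ol F1.
- An Appel reaction (CBr4, PPh3, 2,6-lutidine, CH2Cl2, −20 °C) converts it into (R,Z)-1-bromo-4-(triethylsilyloxy)non-2-ene F2.
- Bromide 12 is treated with PhSO2Na in DMF to give 6-[3,5-bis(triisopropylsilyloxy)phenyl]hexyl phenyl sulfone F3.
- Its lithio derivative (n-BuLi, THF, −78 °C) is alkylated with F2 at the primary carbon to give the C6'-phenylsulfonyl derivative of 14 F4.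
- Reductive desulfonylation of this homoallylic sulfone (Na/Hg, Na2HPO4, MeOH–THF, −20 °C) should give 14 without moving the alkene.

Step 2.
- What may go wrong: insufficient enantioface discrimination by the ligand, or leakage into 1,2-addition.
- The fallback sets out from 1 and comes back at 5. It sets C10' by reagent-controlled epoxidation and the Z alkene by alkyne semi-hydrogenation.
- Luche reduction of 1 gives (E)-oct-2-en-1-ol F5.
- Sharpless asymmetric epoxidation with D-(−)-diisopropyl tartrate gives [(2R,3R)-3-pentyloxiran-2-yl]methanol F6.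
- PPh3/CCl4 with NaHCO3 gives (2S,3R)-2-(chloromethyl)-3-pentyloxirane F7.
- Base-induced double elimination with n-BuLi (3 equiv, THF, −78 → −30 °C) keeps the C–O bond of the carbinol carbon and gives (R)-oct-1-yn-3-ol F8.
- Its dianion (n-BuLi, 2 equiv) is hydroxymethylated with paraformaldehyde to (R)-non-2-yne-1,4-diol F9.
- Hydrogenation over Lindlar catalyst with quinoline should give 5.

Step 7.
- What may go wrong: loss of an aryl silyl ether under the aqueous base, slow hydrolysis of the primary bromide, or protodeboronation of the alkylborane before transmetalation.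
- The fallback sets out from 9 and comes back at 12. It is base-free and replaces the palladium coupling by a copper-catalysed Grignard alkylation.
- Magnesium insertion into 9 (Mg, THF) gives 3,5-bis(triisopropylsilyloxy)phenylmagnesium bromide F10.
- F10 is added to a fourfold excess of 1,6-dibromohexane with Li2CuCl4 (cat.) in THF at 0 °C. The excess dibromide is distilled off to leave 12.

**Further compounds**
F1 | step 8 | (R,Z)-4-(triethylsilyloxy)non-2-en-1-ol | CCCCC[C@H](/C=C\CO)O[Si](CC)(CC)CC
F2 | step 8 | (R,Z)-1-bromo-4-(triethylsilyloxy)non-2-ene | CCCCC[C@H](/C=C\CBr)O[Si](CC)(CC)CC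
F3 | step 8 | 6-[3,5-bis(triisopropylsilyloxy)phenyl]hexyl phenyl sulfone | O=S(=O)(CCCCCCc1cc(O[Si](C(C)C)(C(C)C)C(C)C)cc(O[Si](C(C)C)(C(C)C)C(C)C)c1)c1ccccc1
F4 | step 8 | C6'-phenylsulfonyl derivative of 14 (both C6' epimers, C10' R, Z alkene) | CCCCC[C@H](/C=C\CC(CCCCCc1cc(O[Si](C(C)C)(C(C)C)C(C)C)cc(O[Si](C(C)C)(C(C)C)C(C)C)c1)S(=O)(=O)c1ccccc1)O[Si](CC)(CC)CC
F5 | step 2 | (E)-oct-2-en-1-ol | CCCCC/C=C/CO
F6 | step 2 | [(2R,3R)-3-pentyloxiran-2-yl]methanol | CCCCC[C@H]1O[C@@H]1CO
F7 | step 2 | (2S,3R)-2-(chloromethyl)-3-pentyloxirane | CCCCC[C@H]1O[C@@H]1CCl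
F8 | step 2 | (R)-oct-1-yn-3-ol | CCCCC[C@H](C#C)O
F9 | step 2 | (R)-non-2-yne-1,4-diol | CCCCC[C@H](C#CCO)O
F10 | step 7 | 3,5-bis(triisopropylsilyloxy)phenylmagnesium bromide | Br[Mg]c1cc(O[Si](C(C)C)(C(C)C)C(C)C)cc(O[Si](C(C)C)(C(C)C)C(C)C)c1
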